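**Retrosynthetic overview**
1. The C3–OH bond is disconnected last: enantioselective C3–O bond formation on racemic isoflavanone 8 sets the only stereocentre (3R).
2. 8 comes from an aromatic Claisen rearrangement of the 4′-O-prenyl ether 7, which comes from site-selective O-prenylation of triol isoflavanone 5.
3. 5 comes from conjugate reduction of isoflavone 4.
4. 4 comes from phloroglucinol (ring A), 2-(4-hydroxy-2-methoxyphenyl)acetic acid (ring B) and one carbon from DMF. Ring C (the pyranone) is the only ring built, in step 1.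

Assumption: 2-(4-hydroxy-2-methoxyphenyl)acetic acid (2) is bought as a catalogue building block; the stereodescriptor in the target SMILES corresponds to 3R.

**Step 1**
Reactants: 1 phloroglucinol (benzene-1,3,5-triol); 2 2-(4-hydroxy-2-methoxyphenyl)acetic acid
Product: 4 5,7-dihydroxy-3-(4-hydroxy-2-methoxyphenyl)-4H-chromen-4-one, via deoxybenzoin 3 (not isolated)
Conditions: BF3·OEt2 (as solvent), 85 °C, 2 h; then DMF, MsCl, 70 °C, 3 h; hot aq. HCl work-up
Reagents that add atoms: N,N-dimethylformamide (DMF), CN(C)C=O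
Why: Friedel–Crafts C-acylation of phloroglucinol by the BF3-activated acid gives deoxybenzoin 3, whose methylene is formylated by the DMF/MsCl Vilsmeier-type reagent and closes ring C with loss of dimethylamine (one-pot deoxybenzoin route to isoflavones); no stereocentre is formed.

**Step 2**
Reactants: 4 5,7-dihydroxy-3-(4-hydroxy-2-methoxyphenyl)-4H-chromen-4-one
Product: 5 (±)-5,7-dihydroxy-3-(4-hydroxy-2-methoxyphenyl)-2,3-dihydro-4H-chromen-4-one
Conditions: HCO2NH4 (5 equiv), 10% Pd/C, MeOH, 65 °C, N2
Reagents that add atoms: none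
Why: Catalytic transfer hydrogenation saturates the C2=C3 double bond while the 5-OH-chelated C4 ketone survives; the new C3 centre is racemic and configurationally labile, which does not matter because step 5 sets it.

**Step 3**
Reactants: 5 (±)-5,7-dihydroxy-3-(4-hydroxy-2-methoxyphenyl)-2,3-dihydro-4H-chromen-4-one; 6 1-bromo-3-methylbut-2-ene (prenyl bromide)
Product: 7 (±)-5,7-dihydroxy-3-{2-methoxy-4-[(3-methylbut-2-en-1-yl)oxy]phenyl}-2,3-dihydro-4H-chromen-4-one
Conditions: KOt-Bu (2.05 equiv), DMF, 0 °C, Ar; then 6 (1.0 equiv), 0 °C to rt; 1 M HCl quench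
Reagents that add atoms: none
Why: Williamson etherification of the 7,4′-dianion, in which the ring B phenoxide (not conjugated to the carbonyl) is much more basic and nucleophilic than the vinylogous-carboxylate 7-phenoxide, so one equivalent of halide goes to O4′; the chelated 5-OH stays protonated.

**Step 4**
Reactants: 7 (±)-5,7-dihydroxy-3-{2-methoxy-4-[(3-methylbut-2-en-1-yl)oxy]phenyl}-2,3-dihydro-4H-chromen-4-one
Product: 8 (±)-5,7-dihydroxy-3-[4-hydroxy-2-methoxy-5-(2-methylbut-3-en-2-yl)phenyl]-2,3-dihydro-4H-chromen-4-one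
Conditions: degassed EtOH–H2O (4:1), 130 °C, sealed tube, 12 h
Reagents that add atoms: none
Why: Aromatic Claisen ([3,3]-sigmatropic) rearrangement, accelerated by the protic medium, transfers the prenyl unit with allylic inversion (giving the 1,1-dimethylallyl group) to the open ortho position C5′ rather than to C3′, which is flanked by OMe; tautomerisation restores the phenol.

**Step 5**
Reactants: 8 (±)-5,7-dihydroxy-3-[4-hydroxy-2-methoxy-5-(2-methylbut-3-en-2-yl)phenyl]-2,3-dihydro-4H-chromen-4-one
Product: 10 (3R)-3,5,7-trihydroxy-3-[4-hydroxy-2-methoxy-5-(2-methylbut-3-en-2-yl)phenyl]-2,3-dihydro-4H-chromen-4-one, via aminoxy ketone 9 (not isolated)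
Conditions: the appropriate enantiomer of 3,3′-bis(2,4,6-triisopropylphenyl)-1,1′-binaphthyl-2,2′-diyl hydrogen phosphate (TRIP, 10 mol %), PhNO (3 equiv, in portions), CHCl3, 5 Å MS, 40 °C, dark, Ar
Reagents that add atoms: nitrosobenzene, O=Nc1ccccc1
Why: Proposed new method: chiral phosphoric acid enol catalysis applied to an isoflavanone carrying free phenols – ketone 8, whose C3–H is benzylic and α to the carbonyl, enolises readily under Brønsted acid, and the bifunctional catalyst (P=O hydrogen-bonded to the enol O–H, P–OH to the nitroso nitrogen) holds the planar ring C enol so that C3 attacks the oxygen of PhNO on the face left open by the triisopropylphenyl walls (O-nitroso aldol forming the C3–O bond; both enantiomers of 8 converge and the quaternary product cannot re-enolise), after which a second PhNO cleaves the O–N bond of 9 to give the tertiary alcohol and azoxybenzene; the closest known reaction type is the chiral phosphoric acid-catalysed α-hydroxylation of 2-aryl cycloalkanones with nitrosobenzene, not shown for chroman-4-ones or unprotected polyphenols, and the sense of induction is not predictable in advance, so it is checked on the first run (chiral HPLC, ECD) to fix the enantiomer of TRIP that delivers (3R)-10.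

**Compound list**
1 | phloroglucinol (benzene-1,3,5-triol) | Oc1cc(O)cc(O)c1 | starting material
2 | 2-(4-hydroxy-2-methoxyphenyl)acetic acid | COc1cc(O)ccc1CC(=O)O | starting material
3 | 2-(4-hydroxy-2-methoxyphenyl)-1-(2,4,6-trihydroxyphenyl)ethan-1-one (deoxybenzoin) | COc1cc(O)ccc1CC(=O)c1c(O)cc(O)cc1O | intermediate (not isolated)
4 | 5,7-dihydroxy-3-(4-hydroxy-2-methoxyphenyl)-4H-chromen-4-one (isoflavone) | COc1cc(O)ccc1C1=COc2cc(O)cc(O)c2C1=O | intermediate
5 | (±)-5,7-dihydroxy-3-(4-hydroxy-2-methoxyphenyl)-2,3-dihydro-4H-chromen-4-one (racemic) | COc1cc(O)ccc1C1COc2cc(O)cc(O)c2C1=O | intermediate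
6 | 1-bromo-3-methylbut-2-ene (prenyl bromide) | CC(C)=CCBr | starting material
7 | (±)-5,7-dihydroxy-3-{2-methoxy-4-[(3-methylbut-2-en-1-yl)oxy]phenyl}-2,3-dihydro-4H-chromen-4-one (racemic) | COc1cc(OCC=C(C)C)ccc1C1COc2cc(O)cc(O)c2C1=O | intermediate
8 | (±)-5,7-dihydroxy-3-[4-hydroxy-2-methoxy-5-(2-methylbut-3-en-2-yl)phenyl]-2,3-dihydro-4H-chromen-4-one (racemic) | C=CC(C)(C)c1cc(C2COc3cc(O)cc(O)c3C2=O)c(OC)cc1O | intermediate
9 | (3R)-5,7-dihydroxy-3-[4-hydroxy-2-methoxy-5-(2-methylbut-3-en-2-yl)phenyl]-3-[(phenylamino)oxy]-2,3-dihydro-4H-chromen-4-one | C=CC(C)(C)c1cc([C@@]2(ONc3ccccc3)COc3cc(O)cc(O)c3C2=O)c(OC)cc1O | intermediate (not isolated)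
10 | (3R)-3,5,7-trihydroxy-3-[4-hydroxy-2-methoxy-5-(2-methylbut-3-en-2-yl)phenyl]-2,3-dihydro-4H-chromen-4-one (CNP0142880.1) | C=CC(C)(C)c1cc([C@@]2(O)COc3cc(O)cc(O)c3C2=O)c(OC)cc1O | target

**Totals**
Total step count: 5. Longest linear sequence: 5 (fully linear).

**Three steps most likely to fail**

First, step 5, the new hydroxylation. The free phenols may compete for the catalyst's hydrogen bonds and erode the ee. Activated PhNO may attack the electron-rich ring positions (C6/C8 of ring A, C3′ of ring B). N-attack may compete with O-attack. Fallback by known chemistry, setting out from 8 and returning at 10: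
- t-BuMe2SiCl and imidazole in DMF cap the 7- and 4′-hydroxyls to give the 7,4′-bis(tert-butyldimethylsilyl) ether of 8 F1.
- NaN(SiMe3)2 (2.2 equiv: 5-phenoxide, then enolate) in THF at −78 °C, followed by the antipode of (8,8-dichlorocamphorylsulfonyl)oxaziridine that delivers the 3R alcohol, gives the (3R)-3-hydroxy bis-silyl ether F2. This is reagent-controlled Davis enolate hydroxylation, established for 3-substituted chroman-4-one enolates.
- Bu4NF buffered by AcOH in THF at 0 °C releases 10.

Second, step 3, the site-selective prenylation. Competing 7-O-alkylation, bis-alkylation or C-alkylation would lower the yield. Fallback by a protecting-group approach, setting out from 5 and returning at 7: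
- i-Pr3SiCl (1.05 equiv) and Et3N in DMF at 0 °C silylate the most acidic 7-OH to give the 7-O-triisopropylsilyl ether of 5 F3.
- K2CO3 and 6 in acetone at 50 °C alkylate the only remaining non-chelated phenol to give the 7-O-silyl 4′-O-prenyl ether F4.
- Bu4NF/AcOH in THF at 0 °C removes the silyl group to give 7.

Third, step 4, the Claisen rearrangement. Possible problems are loss of the prenyl group by heterolysis, some attack at C3′, abnormal Claisen isomerisation on overheating, and air oxidation of the isoflavanone during long heating. Fallback that moves the rearrangement to the thermally robust isoflavone and replaces hydrogenation by hydride reduction, setting out from 4 and returning at 8: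
- KOt-Bu (2.05 equiv) and 6 in DMF convert 4 into the 4′-O-prenyl isoflavone F5.
- Heating in PhNEt2 at 190 °C gives the 5′-(1,1-dimethylallyl) isoflavone F6.
- Excess i-Bu2AlH in THF–toluene at −70 °C effects 1,4-reduction via the aluminium enolate, leaving the vinyl group untouched, and gives 8 on work-up.

**Further compounds**
F1 | step 5 | (±)-7-[(tert-butyldimethylsilyl)oxy]-3-{4-[(tert-butyldimethylsilyl)oxy]-2-methoxy-5-(2-methylbut-3-en-2-yl)phenyl}-5-hydroxy-2,3-dihydro-4H-chromen-4-one | C=CC(C)(C)c1cc(C2COc3cc(O[Si](C)(C)C(C)(C)C)cc(O)c3C2=O)c(OC)cc1O[Si](C)(C)C(C)(C)C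
F2 | step 5 | (3R)-7-[(tert-butyldimethylsilyl)oxy]-3-{4-[(tert-butyldimethylsilyl)oxy]-2-methoxy-5-(2-methylbut-3-en-2-yl)phenyl}-3,5-dihydroxy-2,3-dihydro-4H-chromen-4-one | C=CC(C)(C)c1cc([C@@]2(O)COc3cc(O[Si](C)(C)C(C)(C)C)cc(O)c3C2=O)c(OC)cc1O[Si](C)(C)C(C)(C)C
F3 | step 3 | (±)-5-hydroxy-3-(4-hydroxy-2-methoxyphenyl)-7-[(triisopropylsilyl)oxy]-2,3-dihydro-4H-chromen-4-one | COc1cc(O)ccc1C1COc2cc(O[Si](C(C)C)(C(C)C)C(C)C)cc(O)c2C1=O
F4 | step 3 | (±)-5-hydroxy-3-{2-methoxy-4-[(3-methylbut-2-en-1-yl)oxy]phenyl}-7-[(triisopropylsilyl)oxy]-2,3-dihydro-4H-chromen-4-one | COc1cc(OCC=C(C)C)ccc1C1COc2cc(O[Si](C(C)C)(C(C)C)C(C)C)cc(O)c2C1=O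
F5 | step 4 | 5,7-dihydroxy-3-{2-methoxy-4-[(3-methylbut-2-en-1-yl)oxy]phenyl}-4H-chromen-4-one | COc1cc(OCC=C(C)C)ccc1C1=COc2cc(O)cc(O)c2C1=O
F6 | step 4 | 5,7-dihydroxy-3-[4-hydroxy-2-methoxy-5-(2-methylbut-3-en-2-yl)phenyl]-4H-chromen-4-one | C=CC(C)(C)c1cc(C2=COc3cc(O)cc(O)c3C2=O)c(OC)cc1O
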